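The numbers in the tables were computed for substances that don't exist, and the scatter is random.

The amounts of J differ between the midnight run (0.14 M) and the spring run (0.22 M), yet both stand at 38.9% of their charge at 40.0 min. So [J] need not be known well, though the flask's 0.10 M lies below both. [X] is 0.50 mM in the flask as in both runs, so I can carry its effect over without knowing its order.

in all of them: X 0.50 mM

| flask | J | remark | time |
|---|---|---|---|
| midnight | 0.14 M | run made earlier |  |
| spring | 0.22 M | run made earlier |  |
| flask | 0.10 M |  | 50 min |

| run | time / min | J / % | E / % |
|---|---|---|---|
| midnight | 3.00 | 92.7 | 5.5 |
| midnight | 8.00 | 83.1 | 16.8 |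
| midnight | 15.0 | 70.7 | 30.2 |
| midnight | 40.0 | 38.9 | 60.7 |
| spring | 3.00 | 93.7 | 7.3 |
| spring | 8.00 | 83.1 | 16.7 |
| spring | 15.0 | 70.5 | 29.8 |
| spring | 40.0 | 38.9 | 60.4 |

(each reading ± 0.5 percentage points)

1. the state of affairs at 50 min: stopped, and by what, or still going (all of J has reacted / it is still moving / no working catalyst is left)
2. share of the J used up at 50 min
3. E at 50 min, in percent of the J charged

- what may be going on: 2 X <-> G; J + X -> X + E
- the reaction counts as stopped when no species that holds the J changes by six tenths of a point or more over the second half of the time

The number to know well is k, which the 40.0 min reading of both runs puts at 0.0236 /min: my decay constant, the share of the J present that goes per minute at this [X], a pseudo-first-order constant. An earlier reading of the midnight run, at 8.00 min, gives 0.0231 /min, and the gap is smaller than that reading's scatter of 7.52 × 10⁻⁴ /min, so one exponential joins these two readings. The scatter of the later reading moves my answer by 0.49 percentage points.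

I reckon J at 30.7% in the flask at 50 min, so 69.3% is used. I expect E to match that, since J + E reads 99.6% in the midnight run at 40.0 min. Over the second half J falls 25 points, so the flask is still moving.

The forecast says it is still moving, with 69% used (67% to 71%) and E at 68.8% (66.5% to 71%), holding that “the same k should apply”.

The flask's state at 50 min is this: it is still moving, with 68.8% used and E at 68.8%.

    2 X ⇌ G, settled at all times (K = 35000 /M)
    J + X → X + E (k = 300 /M/min)

J left in the flask is 31%, against my 30.7%. X stands at 15.5% of its charge at 5.00 min and 15.5% at 50.0 min, with G at 84.5%. With the time held, X charged at 0.389 mM or 0.648 mM moves the share used in the flask by 5 points. The neighbouring flask has the same charges and is read at 2.0 h, where X is still 15.5%. There k puts J at 5.89%; that flask holds 6.10% J and 93.9% E.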